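**Retrosynthetic overview**

1. Target ⇒ endo [4+2] of the two unprotected biogenetic partners, morachalcone A (dienophile) and 6-[(E)-3-methylbuta-1,3-dienyl]norartocarpetin (diene). The cyclohexene and all three stereocentres are made in the last step on a chiral boron template.
2. Diene ⇒ Suzuki coupling of 6-iodonorartocarpetin with an (E)-dienyl boronate (enyne + pinacolborane). The iodide ⇒ 5-OH-directed C6 iodination of a 7,2',4'-tri-O-methyl flavone, then O-demethylation.
3. Flavone pyranone ring ⇒ one-pot chalcone → flavanone → flavone sequence from 2',6'-dihydroxy-4'-methoxyacetophenone and 2,4-dimethoxybenzaldehyde.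
4. Morachalcone A ⇒ Claisen–Schmidt condensation of 3-C-prenylresacetophenone with 2,4-dihydroxybenzaldehyde; the prenyl group comes from direct C-prenylation.
5. Ring order: flavone pyranone ring first (step 1), cyclohexene last (step 8).

Locants used below: C3'' carries the flavone, C4'' the aroyl group, C5'' the 2,4-dihydroxyphenyl group. The target is (3''S,4''R,5''S), i.e. 3'',4''-cis and 4'',5''-trans.

Assumption: (R)-VANOL is taken as the ligand antipode that leads to the (3''S,4''R,5''S) series; the sense of induction is checked on the first run, and (S)-VANOL is used in the same step if the mirror image forms.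

**Route**

Step 1
Reactants: 1 1-(2,6-dihydroxy-4-methoxyphenyl)ethanone; 2 2,4-dimethoxybenzaldehyde
Product: 5 2-(2,4-dimethoxyphenyl)-5-hydroxy-7-methoxy-4H-chromen-4-one, via chalcone 3 (not isolated), via flavanone 4 (not isolated)
Conditions: pyrrolidine (0.5 equiv), I2 (10 mol%), DMSO, 150 °C
Reagents that add atoms: none
Why: Domino Claisen–Schmidt condensation / oxa-Michael cyclisation / I2–DMSO dehydrogenation: pyrrolidine condenses 1 with 2 to chalcone 3, either of its two equivalent ortho-hydroxyls closes the ring to flavanone 4 (no regiochemical choice), and catalytic iodine with DMSO as terminal oxidant desaturates C2–C3, which is the chalcone → flavanone → flavone order used in the plant; no stereocentre survives.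

Step 2
Reactants: 5 2-(2,4-dimethoxyphenyl)-5-hydroxy-7-methoxy-4H-chromen-4-one
Product: 6 2-(2,4-dimethoxyphenyl)-5-hydroxy-6-iodo-7-methoxy-4H-chromen-4-one
Conditions: BnMe3N·ICl2 (1.05 equiv), CaCO3 (1.5 equiv), CH2Cl2–MeOH (5:2), rt
Reagents that add atoms: benzyltrimethylammonium dichloroiodate, C[N+](C)(C)Cc1ccccc1.Cl[I-]Cl
Why: Electrophilic aromatic iodination (Kajigaeshi reagent): under these neutral conditions only the phenolic ring A reacts, the aryl methyl ether ring B being inert, and the free 5-OH steers iodine to its ortho position C6 rather than C8, the known preference of 5-hydroxy-7-alkoxyflavones with this reagent.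

Step 3
Reactants: 6 2-(2,4-dimethoxyphenyl)-5-hydroxy-6-iodo-7-methoxy-4H-chromen-4-one
Product: 7 2-(2,4-dihydroxyphenyl)-5,7-dihydroxy-6-iodo-4H-chromen-4-one
Conditions: BBr3 (8 equiv), CH2Cl2, −78 °C → rt; then ice-water
Reagents that add atoms: none
Why: Lewis-acid ether cleavage (BBr3 demethylation): boron binds each ArOMe oxygen and bromide removes the methyl group by SN2, while the aryl iodide and the chromone are inert, as in the standard preparation of 2-iodoresorcinols from their dimethyl ethers.

Step 4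
Reactants: 8 2-methylbut-1-en-3-yne; 9 pinacolborane
Product: 10 4,4,5,5-tetramethyl-2-[(1E)-3-methylbuta-1,3-dien-1-yl]-1,3,2-dioxaborolane
Conditions: Cp2Zr(H)Cl (5 mol%), Et3N (10 mol%), neat, 60 °C
Reagents that add atoms: none
Why: Zirconium-catalysed hydroboration of a terminal alkyne: syn, anti-Markovnikov addition of H–B across the triple bond gives only the (E)-alkenylboronate and leaves the 1,1-disubstituted alkene untouched.

Step 5
Reactants: 7 2-(2,4-dihydroxyphenyl)-5,7-dihydroxy-6-iodo-4H-chromen-4-one; 10 4,4,5,5-tetramethyl-2-[(1E)-3-methylbuta-1,3-dien-1-yl]-1,3,2-dioxaborolane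
Product: 11 2-(2,4-dihydroxyphenyl)-5,7-dihydroxy-6-[(1E)-3-methylbuta-1,3-dien-1-yl]-4H-chromen-4-one
Conditions: SPhos Pd G3 (5 mol%), K3PO4 (6 equiv), THF–H2O (4:1, degassed), 45 °C, dark; pH 5 phosphate buffer at 0 °C; used at once
Reagents that add atoms: none
Why: Suzuki–Miyaura cross-coupling: the C–I bond is the only site for oxidative addition, the bulky electron-rich biarylphosphine copes with the di-ortho-oxygenated aryl iodide, the alkenyl group transfers with retention of E geometry, and the basic medium keeps the product as a phenoxide so the acid-labile diene does not close to a chromene.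

Step 6
Reactants: 12 1-(2,4-dihydroxyphenyl)ethanone; 13 1-bromo-3-methylbut-2-ene (prenyl bromide)
Product: 14 1-[2,4-dihydroxy-3-(3-methylbut-2-en-1-yl)phenyl]ethanone
Conditions: KOH (10% aq., 2 equiv), 0 °C → rt; chromatography
Reagents that add atoms: none
Why: Aromatic C-prenylation of a phenoxide: in aqueous alkali the ambident resorcinol anion alkylates on carbon, preferentially at C3 between the two oxygens, mirroring the prenyltransferase step, and the 5-prenyl and O-prenyl isomers are removed by chromatography (expect about 25–35%).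

Step 7
Reactants: 14 1-[2,4-dihydroxy-3-(3-methylbut-2-en-1-yl)phenyl]ethanone; 15 2,4-dihydroxybenzaldehyde
Product: 16 morachalcone A, (E)-1-[2,4-dihydroxy-3-(3-methylbut-2-en-1-yl)phenyl]-3-(2,4-dihydroxyphenyl)prop-2-en-1-one
Conditions: KOH (60% aq.), EtOH, rt, Ar, 48 h; then 1 M HCl to pH 5 at 0 °C
Reagents that add atoms: none
Why: Claisen–Schmidt (crossed aldol) condensation: the methyl ketone enolate adds to the aldehyde and E1cB loss of hydroxide gives the thermodynamically favoured E-enone, the prenyl group being inert to base.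

Step 8
Reactants: 16 morachalcone A; 11 2-(2,4-dihydroxyphenyl)-5,7-dihydroxy-6-[(1E)-3-methylbuta-1,3-dien-1-yl]-4H-chromen-4-one
Product: 19 target CNP0270206.1 (3''S,4''R,5''S; artonin I), via chalcone boron chelate 17 (not isolated), via cycloadduct boron chelate 18 (not isolated)
Conditions: (R)-VANOL, BH3·THF, AcOH (1.2 equiv each), THF, rt, 1 h; add 16, 30 min; add 11 (1.5 equiv), 4 Å MS, rt → 40 °C; neutral H2O quench; preparative HPLC (removes the exo 3''R isomer)
Reagents that add atoms: none
Why: Proposed new method: the 2'-OH/C=O pair of 16 is the strongest boron binding site and gives the tetracoordinate chelate 17, whose LUMO-lowered s-cis enone is shielded on one face by the VANOL wall, so the electron-rich diene 11 adds to the open face through the endo transition state (aroyl under the diene, 3'',4''-cis) while the E-alkene geometry is carried over as 4'',5''-trans, setting 3''S, 4''R and 5''S in one operation with regiochemistry fixed by the large HOMO coefficient at the diene CH2 terminus and the large LUMO coefficient at the chalcone β-carbon; the closest known reaction type is the chiral boron–biaryldiol-mediated asymmetric Diels–Alder cycloaddition of 2'-hydroxychalcones with O-acylated partners, and the new element is running it on both unprotected polyphenols, which rests on the chelating diol and the chelating hydroxyketone outcompeting monodentate phenols for boron.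

**Compound list**

1 | 1-(2,6-dihydroxy-4-methoxyphenyl)ethanone | CC(=O)c1c(O)cc(OC)cc1O | starting material
2 | 2,4-dimethoxybenzaldehyde | COc1ccc(C=O)c(OC)c1 | starting material
3 | (E)-1-(2,6-dihydroxy-4-methoxyphenyl)-3-(2,4-dimethoxyphenyl)prop-2-en-1-one | COc1cc(O)c(C(=O)/C=C/c2ccc(OC)cc2OC)c(O)c1 | intermediate
4 | racemic 2-(2,4-dimethoxyphenyl)-5-hydroxy-7-methoxychroman-4-one | COc1ccc(C2CC(=O)c3c(O)cc(OC)cc3O2)c(OC)c1 | intermediate
5 | 2-(2,4-dimethoxyphenyl)-5-hydroxy-7-methoxy-4H-chromen-4-one | COc1ccc(-c2cc(=O)c3c(O)cc(OC)cc3o2)c(OC)c1 | intermediate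
6 | 2-(2,4-dimethoxyphenyl)-5-hydroxy-6-iodo-7-methoxy-4H-chromen-4-one | COc1ccc(-c2cc(=O)c3c(O)c(I)c(OC)cc3o2)c(OC)c1 | intermediate
7 | 2-(2,4-dihydroxyphenyl)-5,7-dihydroxy-6-iodo-4H-chromen-4-one | Oc1ccc(-c2cc(=O)c3c(O)c(I)c(O)cc3o2)c(O)c1 | intermediate
8 | 2-methylbut-1-en-3-yne | CC(=C)C#C | starting material
9 | pinacolborane | CC1(C)OBOC1(C)C | starting material
10 | 4,4,5,5-tetramethyl-2-[(1E)-3-methylbuta-1,3-dien-1-yl]-1,3,2-dioxaborolane | CC(=C)/C=C/B1OC(C)(C)C(C)(C)O1 | intermediate
11 | 2-(2,4-dihydroxyphenyl)-5,7-dihydroxy-6-[(1E)-3-methylbuta-1,3-dien-1-yl]-4H-chromen-4-one | CC(=C)/C=C/c1c(O)cc2oc(-c3ccc(O)cc3O)cc(=O)c2c1O | intermediate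
12 | 1-(2,4-dihydroxyphenyl)ethanone | CC(=O)c1ccc(O)cc1O | starting material
13 | 1-bromo-3-methylbut-2-ene | CC(C)=CCBr | starting material
14 | 1-[2,4-dihydroxy-3-(3-methylbut-2-en-1-yl)phenyl]ethanone | CC(C)=CCc1c(O)ccc(C(C)=O)c1O | intermediate
15 | 2,4-dihydroxybenzaldehyde | O=Cc1ccc(O)cc1O | starting material
16 | morachalcone A | CC(C)=CCc1c(O)ccc(C(=O)/C=C/c2ccc(O)cc2O)c1O | intermediate
17 | (R)-VANOL borate chelate of morachalcone A, boron on the 2'-oxygen and the carbonyl oxygen (axial chirality not encoded) | CC(C)=CCc1c(O)ccc2c1O[B-]3(Oc4c(c(-c5ccccc5)cc5ccccc45)-c4c(O3)c5ccccc5cc4-c4ccccc4)[O+]=C2/C=C/c1ccc(O)cc1O | intermediate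
18 | (R)-VANOL borate chelate of the endo cycloadduct, 3''S,4''R,5''S (axial chirality not encoded) | CC(C)=CCc1c(O)ccc2c1O[B-]3(Oc4c(c(-c5ccccc5)cc5ccccc45)-c4c(O3)c5ccccc5cc4-c4ccccc4)[O+]=C2[C@H]6[C@@H](c7c(O)cc8oc(-c9ccc(O)cc9O)cc(=O)c8c7O)C=C(C)C[C@@H]6c1ccc(O)cc1O | intermediate
19 | target CNP0270206.1 (artonin I), 3''S,4''R,5''S | CC(C)=CCc1c(O)ccc(C(=O)[C@H]2[C@@H](c3c(O)cc4oc(-c5ccc(O)cc5O)cc(=O)c4c3O)C=C(C)C[C@@H]2c2ccc(O)cc2O)c1O | target

**Totals and risks**

Total step count: 8. Longest linear sequence: 5 steps (steps 1, 2, 3, 5, 8).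

Three steps most likely to fail:

Step 8. The free phenols may scramble the ligand on boron, diene 11 may close to a chromene, and the endo/exo ratio may be poor. The fallback sets out from 16 and 11. Each is acetylated with Ac2O/pyridine at 0 °C, which leaves the carbonyl-chelated hydroxyl free, to give morachalcone A 2,4,4'-tri-O-acetate F1 and the diene 7,2',4'-tri-O-acetate F2. These are combined under the same (R)-VANOL/BH3·THF/AcOH promotion, now the precedented protected variant, to give the endo cycloadduct hexa-O-acetate F3 after separation from the exo isomer. Brief K2CO3/MeOH at 0 °C (short, to avoid C4'' epimerisation) removes the acetates and the route is rejoined at 19.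

Step 5. The polyphenoxide iodide may couple sluggishly or lose iodine, and free 11 is fragile. The fallback sets out from 7. Peracetylation (Ac2O, pyridine, DMAP) gives 6-iodonorartocarpetin tetra-O-acetate F4. Coupling with 10 under anhydrous conditions (Pd(PPh3)4, K3PO4, dioxane, 80 °C) gives the diene tetra-O-acetate F5, a stable storage form. K2CO3/MeOH at 0 °C just before use returns to 11.

Step 7. The dianion of 2,4-dihydroxybenzaldehyde is a poor electrophile, so conversion may be low. The fallback sets out from 15. MOMCl/i-Pr2NEt in CH2Cl2 gives 2,4-bis(methoxymethoxy)benzaldehyde F6. This condenses cleanly with 14 (KOH, EtOH, rt) to 2,4-di-O-methoxymethyl morachalcone A F7. 3 M HCl/MeOH at rt, stopped before the prenyl group can cyclise, returns to 16.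

**Further compounds**

F1 | step 8 | morachalcone A 2,4,4'-tri-O-acetate (2'-OH free) | CC(C)=CCc1c(OC(C)=O)ccc(C(=O)/C=C/c2ccc(OC(C)=O)cc2OC(C)=O)c1O
F2 | step 8 | 7,2',4'-tri-O-acetate of diene 11 (5-OH free) | CC(=C)/C=C/c1c(OC(C)=O)cc2oc(-c3ccc(OC(C)=O)cc3OC(C)=O)cc(=O)c2c1O
F3 | step 8 | endo cycloadduct hexa-O-acetate, 3''S,4''R,5''S | CC(C)=CCc1c(OC(C)=O)ccc(C(=O)[C@H]2[C@@H](c3c(OC(C)=O)cc4oc(-c5ccc(OC(C)=O)cc5OC(C)=O)cc(=O)c4c3O)C=C(C)C[C@@H]2c2ccc(OC(C)=O)cc2OC(C)=O)c1O
F4 | step 5 | 6-iodonorartocarpetin tetra-O-acetate | CC(=O)Oc1ccc(-c2cc(=O)c3c(OC(C)=O)c(I)c(OC(C)=O)cc3o2)c(OC(C)=O)c1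
F5 | step 5 | tetra-O-acetate of diene 11 | CC(=C)/C=C/c1c(OC(C)=O)cc2oc(-c3ccc(OC(C)=O)cc3OC(C)=O)cc(=O)c2c1OC(C)=O
F6 | step 7 | 2,4-bis(methoxymethoxy)benzaldehyde | COCOc1ccc(C=O)c(OCOC)c1
F7 | step 7 | 2,4-di-O-methoxymethyl morachalcone A | CC(C)=CCc1c(O)ccc(C(=O)/C=C/c2ccc(OCOC)cc2OCOC)c1O
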